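**Plan**

1. Numbering: pyran O1, C2 (Me, carbocycle), C3 (OAc), C4, C5 (Br), C6 (Me2); carbocycle C1' (on C2), C3' (Br), C4' (Me, Cl), C6' (OH). O1 lies between the fully substituted carbons C2 and C6. With C2 taken back to an ester carbonyl, both C–O bonds come from acylating a tertiary C6 alcohol, and the 3,4-dihydro-2H-pyran ring closes at C2=C3 by carbonyl olefination and metathesis.
2. Retrosynthetic cuts, in order: C6'–O–Si; C4'–Cl and C3'–Br (back to a ring epoxide, then the C3'=C4' alkene); the acetate; C2–CH3 and C3–O (back to the cyclic enol ether); C2=C3; the ester C–O1 bond; C3'=C4' (ring-closing metathesis) and C1'–C6' (aldol); the two C6–CH3 bonds.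
3. Forward: the cyclohexene is built first (aldol, then metathesis) and esterified with the tertiary bromohydrin; the pyran ring is then closed, and the pyran and the carbocycle are functionalised in that order.
4. Stereochemistry: C5 from L-allylglycine; C1' and C6' from an Evans syn-aldol; C2 and C3 from epoxidation of the enol ether anti to C5–Br and trans-diaxial opening by methyl; C3' and C4' from epoxidation anti to the C1'/C6' substituents followed by two openings under neighbouring-group and ring-conformational control.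
5. Direct BrCl addition to the ring alkene is avoided: with the pyranyl group equatorial, diaxial Markovnikov addition would give the other trans-dihalide.

Key step: step 11

Assumption: the SMILES is read as (2S,3S,5S) in the pyran and (1'S,3'R,4'R,6'R) in the carbocycle, with C6'–OH cis to the pyranyl group; every compound below is a single enantiomer.

**Route**

Step 1
Reactants: 1 L-allylglycine, (S)-2-aminopent-4-enoic acid
Product: 2 (S)-2-bromopent-4-enoic acid
Conditions: NaNO2, 48% aq HBr, 0 °C
Reagents that add atoms: hydrogen bromide, Br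
Why: Diazotisation of the α-amino acid proceeds through the α-lactone formed by carboxylate participation, so bromide enters with net retention (double inversion) and the S centre of 1 becomes C5 of the target.

Step 2
Reactants: 2 (S)-2-bromopent-4-enoic acid
Product: 3 methyl (S)-2-bromopent-4-enoate
Conditions: MeOH, H2SO4 (cat.), 25 °C
Reagents that add atoms: methanol, CO
Why: Fischer esterification under acid should neither enolise nor displace the α-bromo centre.

Step 3
Reactants: 3 methyl (S)-2-bromopent-4-enoate
Product: 4 (S)-3-bromo-2-methylhex-5-en-2-ol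
Conditions: MeMgBr (3 equiv), Et2O, −78 → −20 °C; cold aq NH4Cl
Reagents that add atoms: methylmagnesium bromide, C[Mg]Br
Why: Double Grignard addition to the ester builds the C6 gem-dimethyl carbinol, and at low temperature the magnesium alkoxide should not close to the epoxide nor the transient α-bromo ketone enolise, so the C–Br centre is kept.

Step 4
Reactants: 5 (S)-4-benzyloxazolidin-2-one; 6 pent-4-enoyl chloride
Product: 7 (S)-4-benzyl-3-(pent-4-enoyl)oxazolidin-2-one
Conditions: n-BuLi, THF, −78 → 0 °C
Reagents that add atoms: none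
Why: N-acylation of the lithiated oxazolidinone is the standard loading of an Evans auxiliary.

Step 5
Reactants: 8 3-methylbut-3-en-1-ol
Product: 9 3-methylbut-3-enal
Conditions: Dess–Martin periodinane, pyridine, CH2Cl2, 0 °C; solution used at once
Reagents that add atoms: none
Why: Dess–Martin oxidation under buffered conditions gives the β,γ-unsaturated aldehyde, which is used immediately to forestall migration of the double bond into conjugation.

Step 6
Reactants: 7 (S)-4-benzyl-3-(pent-4-enoyl)oxazolidin-2-one; 9 3-methylbut-3-enal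
Product: 11 (S)-4-benzyl-3-[(2S,3R)-2-allyl-3-hydroxy-5-methylhex-5-enoyl]oxazolidin-2-one, via Z-boron enolate 10 (not isolated)
Conditions: Bu2BOTf, i-Pr2NEt, CH2Cl2, 0 °C; then 9, −78 → 0 °C; H2O2, MeOH, pH 7 buffer
Reagents that add atoms: none
Why: Evans syn-aldol reaction in which the Z dibutylboron enolate reacts through a Zimmerman–Traxler chair on the face away from the benzyl group, setting C1' (S) and C6' (R) in the syn relationship that becomes cis on the ring.

Step 7
Reactants: 11 (S)-4-benzyl-3-[(2S,3R)-2-allyl-3-hydroxy-5-methylhex-5-enoyl]oxazolidin-2-one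
Product: 12 (S)-4-benzyl-3-[(2S,3R)-2-allyl-3-(tert-butyldimethylsilyloxy)-5-methylhex-5-enoyl]oxazolidin-2-one
Conditions: TBSOTf, 2,6-lutidine, CH2Cl2, −78 → 0 °C
Reagents that add atoms: tert-butyldimethylsilyl trifluoromethanesulfonate, CC(C)(C)[Si](C)(C)OS(=O)(=O)C(F)(F)F
Why: Silylation of the hindered secondary alcohol with the silyl triflate gives an ether that later keeps the C6' oxygen from directing or participating.

Step 8
Reactants: 12 (S)-4-benzyl-3-[(2S,3R)-2-allyl-3-(tert-butyldimethylsilyloxy)-5-methylhex-5-enoyl]oxazolidin-2-one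
Product: 13 (S)-4-benzyl-3-[(1S,6R)-6-(tert-butyldimethylsilyloxy)-4-methylcyclohex-3-ene-1-carbonyl]oxazolidin-2-one
Conditions: second-generation Grubbs catalyst (H2IMes)(PCy3)Cl2Ru=CHPh (3 mol %), CH2Cl2, 40 °C
Reagents that add atoms: none
Why: Ring-closing metathesis of the vinyl and 1,1-disubstituted alkenes closes the cyclohexene and forms the trisubstituted C3'=C4' bond with loss of ethene.

Step 9
Reactants: 13 (S)-4-benzyl-3-[(1S,6R)-6-(tert-butyldimethylsilyloxy)-4-methylcyclohex-3-ene-1-carbonyl]oxazolidin-2-one
Product: 15 (1S,6R)-6-(tert-butyldimethylsilyloxy)-4-methylcyclohex-3-ene-1-carboxylic acid, via peroxy acid 14 (not isolated)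
Conditions: LiOH, H2O2, THF/H2O, 0 °C; then Na2SO3
Reagents that add atoms: hydrogen peroxide, OO
Why: Hydroperoxide attacks the exocyclic imide carbonyl selectively (Evans auxiliary cleavage), sulfite reduces the peracid, and the auxiliary is released without epimerisation at C1'.

Step 10
Reactants: 15 (1S,6R)-6-(tert-butyldimethylsilyloxy)-4-methylcyclohex-3-ene-1-carboxylic acid; 4 (S)-3-bromo-2-methylhex-5-en-2-ol
Product: 17 (S)-3-bromo-2-methylhex-5-en-2-yl (1S,6R)-6-(tert-butyldimethylsilyloxy)-4-methylcyclohex-3-ene-1-carboxylate, via acid chloride 16 (not isolated)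
Conditions: 1-chloro-N,N,2-trimethylprop-1-en-1-amine (Ghosez reagent), CH2Cl2, 0 → 25 °C; then 4, DMAP, CH2Cl2, 25 → 40 °C
Reagents that add atoms: none
Why: Acylation of a tertiary alcohol by an acid chloride under DMAP acyl-transfer catalysis, with the acid chloride made under neutral conditions and no alkoxide generated, so the bromohydrin cannot close to an epoxide.

Step 11
Reactants: 17 (S)-3-bromo-2-methylhex-5-en-2-yl (1S,6R)-6-(tert-butyldimethylsilyloxy)-4-methylcyclohex-3-ene-1-carboxylate
Product: 19 (S)-3-bromo-2,2-dimethyl-6-[(1S,6R)-6-(tert-butyldimethylsilyloxy)-4-methylcyclohex-3-en-1-yl]-3,4-dihydro-2H-pyran, via acyclic enol ether 18 (not isolated)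
Conditions: Tebbe reagent Cp2Ti(μ-CH2)(μ-Cl)AlMe2 (4 equiv), pyridine (cat.), THF, 0 → 25 °C; then 65 °C
Reagents that add atoms: none
Why: Titanocene methylidene released from the Tebbe reagent adds to the ester C=O ([2+2], then cycloreversion) to give the acyclic enol ether 18 and Cp2TiO; on heating, a further equivalent takes up the terminal vinyl group, loses ethene to become a titanium alkylidene and closes onto the enol ether C=CH2 by a second [2+2]/cycloreversion, which forms C2=C3 and returns Cp2Ti=CH2. The closest known reaction type is the Tebbe-mediated olefinic ester cyclisation used for six- and seven-membered cyclic enol ethers of polyethers (carbonyl olefination followed by enol ether–olefin ring-closing metathesis). The 3,4-dihydro-2H-pyran closes by ring-closing metathesis at C2=C3, so neither of the hindered bonds O1–C2 and O1–C6 has to be made by substitution. No stereocentre is formed, and C5, C1' and C6' are not involved. The carbene must choose the monosubstituted vinyl group over the trisubstituted ring alkene, which the steric demand of titanacyclobutane formation should secure, and the C5–Br bond must survive, which is favoured by the absence of zinc or other reducing metal and by tempering the aluminium Lewis acid with pyridine in THF.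

Step 12
Reactants: 19 (S)-3-bromo-2,2-dimethyl-6-[(1S,6R)-6-(tert-butyldimethylsilyloxy)-4-methylcyclohex-3-en-1-yl]-3,4-dihydro-2H-pyran
Product: 21 (2S,3S,5S)-5-bromo-2-[(1S,6R)-6-(tert-butyldimethylsilyloxy)-4-methylcyclohex-3-en-1-yl]-2,6,6-trimethyltetrahydro-2H-pyran-3-ol, via enol-ether epoxide 20 (not isolated)
Conditions: DMDO (acetone-free, CH2Cl2), −78 → −40 °C; then MeMgCl, THF, −78 → 0 °C
Reagents that add atoms: dimethyldioxirane, CC1(C)OO1; methylmagnesium chloride, C[Mg]Cl
Why: Chemoselective epoxidation of the electron-rich enol ether (much faster than the trisubstituted ring alkene) should occur on the face opposite the C5 bromide, and the Grignard reagent should then open the ketal-type epoxide at C2 with inversion along the trans-diaxial (Fürst–Plattner) path, as in C-glycoside formation from glycal epoxides, which places methyl at C2 trans to the C3 hydroxyl and sets C2 (S) and C3 (S).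

Step 13
Reactants: 21 (2S,3S,5S)-5-bromo-2-[(1S,6R)-6-(tert-butyldimethylsilyloxy)-4-methylcyclohex-3-en-1-yl]-2,6,6-trimethyltetrahydro-2H-pyran-3-ol
Product: 22 (2S,3S,5S)-5-bromo-2-[(1S,6R)-6-(tert-butyldimethylsilyloxy)-4-methylcyclohex-3-en-1-yl]-2,6,6-trimethyltetrahydro-2H-pyran-3-yl acetate
Conditions: Ac2O, DMAP, Et3N, CH2Cl2, 25 °C
Reagents that add atoms: acetic anhydride, CC(=O)OC(C)=O
Why: DMAP-catalysed acetylation of the hindered axial C3 alcohol installs the acetate of the target before the ring alkene is oxidised.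

Step 14
Reactants: 22 (2S,3S,5S)-5-bromo-2-[(1S,6R)-6-(tert-butyldimethylsilyloxy)-4-methylcyclohex-3-en-1-yl]-2,6,6-trimethyltetrahydro-2H-pyran-3-yl acetate
Product: 23 (3'S,4'R)-3',4'-epoxide of 22, oxirane oxygen trans to the C1' and C6' substituents
Conditions: m-CPBA, CH2Cl2, 0 °C
Reagents that add atoms: 3-chloroperoxybenzoic acid, OOC(=O)c1cccc(Cl)c1
Why: Prilezhaev epoxidation of the only remaining alkene, with the peracid approaching from the face opposite the cis C1' pyranyl and axial C6' silyloxy groups.

Step 15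
Reactants: 23 (3'S,4'R)-3',4'-epoxide of 22
Product: 24 (3'S,4'S)-4'-bromo-3'-hydroxy compound (trans-diaxial bromohydrin; tertiary Br cis to the C1' and C6' substituents, C3'–OH trans to them)
Conditions: LiBr, AcOH, THF, 0 → 25 °C
Reagents that add atoms: lithium bromide, [Li+].[Br-]
Why: Acid-assisted epoxide opening by bromide in which the trans-diaxial (Fürst–Plattner) and Markovnikov preferences coincide at C4', giving with inversion the tertiary axial bromide anti-periplanar to the axial C3' hydroxyl.

Step 16
Reactants: 24 (3'S,4'S)-4'-bromo-3'-hydroxy compound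
Product: 26 (3'R,4'R)-3'-bromo-4'-chloro O-silyl ether of the target, via chlorosulfite 25 (not isolated)
Conditions: SOCl2, pyridine, CH2Cl2, −20 → 25 °C
Reagents that add atoms: thionyl chloride, O=S(Cl)Cl
Why: Substitution with anchimeric assistance, in which the anti-periplanar bromine expels the chlorosulfite with inversion at C3' to give a bromonium ion on the face of the C1' substituent and chloride opens it at the tertiary, more cationic terminus C4' (Markovnikov) with a second inversion there, so bromine ends at C3' (R) and chlorine at C4' (R).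

Step 17
Reactants: 26 (3'R,4'R)-3'-bromo-4'-chloro O-silyl ether of the target
Product: 27 (2S,3S,5S)-5-bromo-2-[(1S,2R,4R,5R)-5-bromo-4-chloro-2-hydroxy-4-methylcyclohexyl]-2,6,6-trimethyltetrahydro-2H-pyran-3-yl acetate (CNP0166766.1)
Conditions: HF·pyridine, THF, 0 → 25 °C
Reagents that add atoms: none
Why: Fluoride-mediated cleavage of the silyl ether under mildly acidic, non-basic conditions should spare the acetate, the tertiary chloride and both bromides.

**Compound list**

1 | L-allylglycine, (S)-2-aminopent-4-enoic acid | C=CC[C@H](N)C(=O)O | starting material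
2 | (S)-2-bromopent-4-enoic acid | C=CC[C@H](Br)C(=O)O | intermediate
3 | methyl (S)-2-bromopent-4-enoate | C=CC[C@H](Br)C(=O)OC | intermediate
4 | (S)-3-bromo-2-methylhex-5-en-2-ol | C=CC[C@H](Br)C(C)(C)O | intermediate
5 | (S)-4-benzyloxazolidin-2-one | O=C1N[C@@H](Cc2ccccc2)CO1 | starting material
6 | pent-4-enoyl chloride | C=CCCC(=O)Cl | starting material
7 | (S)-4-benzyl-3-(pent-4-enoyl)oxazolidin-2-one | C=CCCC(=O)N1[C@@H](Cc2ccccc2)COC1=O | intermediate
8 | 3-methylbut-3-en-1-ol | CC(=C)CCO | starting material
9 | 3-methylbut-3-enal | CC(=C)CC=O | intermediate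
10 | Z-dibutylboron enolate of 7 | C=CC/C=C(\OB(CCCC)CCCC)N1[C@@H](Cc2ccccc2)COC1=O | intermediate
11 | (S)-4-benzyl-3-[(2S,3R)-2-allyl-3-hydroxy-5-methylhex-5-enoyl]oxazolidin-2-one | C=CC[C@@H]([C@H](O)CC(C)=C)C(=O)N1[C@@H](Cc2ccccc2)COC1=O | intermediate
12 | (S)-4-benzyl-3-[(2S,3R)-2-allyl-3-(tert-butyldimethylsilyloxy)-5-methylhex-5-enoyl]oxazolidin-2-one | C=CC[C@@H]([C@H](O[Si](C)(C)C(C)(C)C)CC(C)=C)C(=O)N1[C@@H](Cc2ccccc2)COC1=O | intermediate
13 | (S)-4-benzyl-3-[(1S,6R)-6-(tert-butyldimethylsilyloxy)-4-methylcyclohex-3-ene-1-carbonyl]oxazolidin-2-one | O=C([C@H]1CC=C(C)C[C@H]1O[Si](C)(C)C(C)(C)C)N1[C@@H](Cc2ccccc2)COC1=O | intermediate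
14 | (1S,6R)-6-(tert-butyldimethylsilyloxy)-4-methylcyclohex-3-ene-1-carboperoxoic acid | OOC(=O)[C@H]1CC=C(C)C[C@H]1O[Si](C)(C)C(C)(C)C | intermediate
15 | (1S,6R)-6-(tert-butyldimethylsilyloxy)-4-methylcyclohex-3-ene-1-carboxylic acid (cis) | OC(=O)[C@H]1CC=C(C)C[C@H]1O[Si](C)(C)C(C)(C)C | intermediate
16 | (1S,6R)-6-(tert-butyldimethylsilyloxy)-4-methylcyclohex-3-ene-1-carbonyl chloride | ClC(=O)[C@H]1CC=C(C)C[C@H]1O[Si](C)(C)C(C)(C)C | intermediate
17 | (S)-3-bromo-2-methylhex-5-en-2-yl (1S,6R)-6-(tert-butyldimethylsilyloxy)-4-methylcyclohex-3-ene-1-carboxylate | C=CC[C@H](Br)C(C)(C)OC(=O)[C@H]1CC=C(C)C[C@H]1O[Si](C)(C)C(C)(C)C | intermediate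
18 | acyclic enol ether: 17 with the ester C=O replaced by C=CH2 (C5 S, C1' S, C6' R) | C=CC[C@H](Br)C(C)(C)OC(=C)[C@H]1CC=C(C)C[C@H]1O[Si](C)(C)C(C)(C)C | intermediate
19 | (S)-3-bromo-2,2-dimethyl-6-[(1S,6R)-6-(tert-butyldimethylsilyloxy)-4-methylcyclohex-3-en-1-yl]-3,4-dihydro-2H-pyran | Br[C@H]1CC=C(OC1(C)C)[C@H]1CC=C(C)C[C@H]1O[Si](C)(C)C(C)(C)C | intermediate
20 | (2R,3S,5S)-2,3-epoxide of 19, oxirane oxygen trans to C5–Br | Br[C@H]1C[C@@H]2O[C@@]2(OC1(C)C)[C@H]1CC=C(C)C[C@H]1O[Si](C)(C)C(C)(C)C | intermediate
21 | (2S,3S,5S)-5-bromo-2-[(1S,6R)-6-(tert-butyldimethylsilyloxy)-4-methylcyclohex-3-en-1-yl]-2,6,6-trimethyltetrahydro-2H-pyran-3-ol | O[C@H]1C[C@H](Br)C(C)(C)O[C@@]1(C)[C@H]1CC=C(C)C[C@H]1O[Si](C)(C)C(C)(C)C | intermediate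
22 | (2S,3S,5S)-5-bromo-2-[(1S,6R)-6-(tert-butyldimethylsilyloxy)-4-methylcyclohex-3-en-1-yl]-2,6,6-trimethyltetrahydro-2H-pyran-3-yl acetate | CC(=O)O[C@H]1C[C@H](Br)C(C)(C)O[C@@]1(C)[C@H]1CC=C(C)C[C@H]1O[Si](C)(C)C(C)(C)C | intermediate
23 | (3'S,4'R)-3',4'-epoxide of 22, oxirane oxygen trans to the C1' and C6' substituents | CC(=O)O[C@H]1C[C@H](Br)C(C)(C)O[C@@]1(C)[C@H]1C[C@@H]2O[C@]2(C)C[C@H]1O[Si](C)(C)C(C)(C)C | intermediate
24 | (3'S,4'S)-4'-bromo-3'-hydroxy compound, trans-diaxial bromohydrin | CC(=O)O[C@H]1C[C@H](Br)C(C)(C)O[C@@]1(C)[C@H]1C[C@H](O)[C@@](C)(Br)C[C@H]1O[Si](C)(C)C(C)(C)C | intermediate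
25 | chlorosulfite of 24 (configuration at sulfur undefined) | CC(=O)O[C@H]1C[C@H](Br)C(C)(C)O[C@@]1(C)[C@H]1C[C@H](OS(=O)Cl)[C@@](C)(Br)C[C@H]1O[Si](C)(C)C(C)(C)C | intermediate
26 | tert-butyldimethylsilyl ether of the target, (3'R,4'R)-3'-bromo-4'-chloro | CC(=O)O[C@H]1C[C@H](Br)C(C)(C)O[C@@]1(C)[C@H]1C[C@@H](Br)[C@](C)(Cl)C[C@H]1O[Si](C)(C)C(C)(C)C | intermediate
27 | (2S,3S,5S)-5-bromo-2-[(1S,2R,4R,5R)-5-bromo-4-chloro-2-hydroxy-4-methylcyclohexyl]-2,6,6-trimethyltetrahydro-2H-pyran-3-yl acetate | CC(=O)O[C@H]1C[C@H](Br)C(C)(C)O[C@@]1(C)[C@H]1C[C@@H](Br)[C@](C)(Cl)C[C@H]1O | target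

**Count**

Total steps: 17. Longest linear sequence: 13 steps (steps 4 and 6 to 17).

**Steps most likely to fail**

Step 11. The doubly hindered ester may be methylenated only sluggishly, and during the heating needed for ring closure titanium species formed by decomposition of the reagent may reduce the C5–Br bond or eliminate it against the neighbouring C6–O bond. The fallback separates the two events. It sets out from 17, which is methylenated with Cp2TiMe2 (toluene, 65 °C), a non-Lewis-acidic source of the same titanium methylidene, and the acyclic enol ether 18 is isolated. The ring is then closed by enol ether–olefin ring-closing metathesis with the second-generation Grubbs catalyst (H2IMes)(PCy3)Cl2Ru=CHPh in toluene at 70 °C, so the C2=C3 bond is made by a ruthenium carbene under neutral, non-reducing conditions. The fallback comes back to the route at 19.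

Step 12. The weakness is poor facial selectivity in the epoxidation: if the oxidant adds on the face of the C5 bromide, opening with inversion would put the C2 methyl group on the wrong face. The fallback sets out from 19. The epoxide formed on the bromide face F1 is treated with AlMe3 (CH2Cl2, −78 → 0 °C), which hands over methyl within the aluminate on the same face as the oxygen, the known way to angular methyl groups of polyethers. This gives the C3-epimeric alcohol F2, in which C2 is already correct. Dess–Martin oxidation gives the 3-ketone F3, and reduction with LiBH(s-Bu)3 (equatorial hydride delivery, axial alcohol trans to the axial C2 methyl) comes back to the route at 21.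

Step 16. The bromonium ion may be opened in the wrong direction, chloride attacking the secondary carbon C3' along the trans-diaxial path instead of the tertiary C4'; proton loss from the cation is a second leak. The fallback sets out from 24 and accepts that course, which gives the trans-diaxial 4'-bromo-3'-chloro isomer F4. Heating this isomer in a polar, non-nucleophilic solvent (MeCN or sulfolane, 80 °C) should bring about the known diaxial-to-diequatorial 1,2-interchange of vicinal dihalides by ion-pair return through the same bromonium ion. Bromine moves to C3' and chlorine to C4', each on its own face, and the fallback comes back to the route at 26.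

**Further compounds**

F0 | step 11 | none | none
F1 | step 12 | (2S,3R,5S)-2,3-epoxide of 19, oxirane oxygen cis to C5–Br | Br[C@H]1C[C@H]2O[C@]2(OC1(C)C)[C@H]1CC=C(C)C[C@H]1O[Si](C)(C)C(C)(C)C
F2 | step 12 | (2S,3R,5S)-5-bromo-2-[(1S,6R)-6-(tert-butyldimethylsilyloxy)-4-methylcyclohex-3-en-1-yl]-2,6,6-trimethyltetrahydro-2H-pyran-3-ol, C3 epimer of 21 | O[C@@H]1C[C@H](Br)C(C)(C)O[C@@]1(C)[C@H]1CC=C(C)C[C@H]1O[Si](C)(C)C(C)(C)C
F3 | step 12 | (2S,5S)-5-bromo-2-[(1S,6R)-6-(tert-butyldimethylsilyloxy)-4-methylcyclohex-3-en-1-yl]-2,6,6-trimethyltetrahydro-2H-pyran-3-one | O=C1C[C@H](Br)C(C)(C)O[C@@]1(C)[C@H]1CC=C(C)C[C@H]1O[Si](C)(C)C(C)(C)C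
F4 | step 16 | (3'S,4'S)-4'-bromo-3'-chloro isomer of 26, trans-diaxial | CC(=O)O[C@H]1C[C@H](Br)C(C)(C)O[C@@]1(C)[C@H]1C[C@H](Cl)[C@@](C)(Br)C[C@H]1O[Si](C)(C)C(C)(C)C
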